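**Plan**
1. Retrosynthesis: the C4 silyl ether, the seven benzyl ethers and the C3–O gallate bond are cut first; ring A is then cut at C4a–C8a, C5–C6 and C7–C8, which also opens ring C and leaves a 1,7-diyne (ethynyl ether on O1, benzyloxyalkyne on C4) plus benzyloxyethyne.
2. Enabling feature: ring A is a phloroglucinol ether with oxygen on C5, C7 and C8a, the pattern that three alkynyl ethers joined head to tail deliver, and it shares its C4a–C8a edge with ring C, so the chain O1–C2–C3–C4 can tether two of the three alkynes.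
3. The diyne is cut at C4–C4a (alkoxyethynyl Grignard reagent + aldehyde), O1–C8a (alkoxide + trichloroethylene) and C2–C1' (aryl Grignard reagent + glycerate amide); benzyloxyethyne, made from benzyl formate, serves both as the C4a–C5 unit and as the C6–C7 unit.
4. Forward: the chain C2–C3–C4 is built linearly, rings C and A then arise together in one cycloaddition, and the gallate is attached afterwards, because an ester would not survive the organometallic steps.
5. Stereochemistry: C3 comes from methyl (S)-glycerate acetonide, C2 from a chelation-controlled ketone reduction (O1 anti to O3), C4 from a Felkin–Anh acetylide addition (O4 anti to O3); the cycloaddition makes no stereocentre.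

Key step: step 13

Assumption: the target is read as the (2R,3S,4S) isomer (2,3-trans, 3,4-cis). In the intermediates silylated on O4 the C3 descriptor reads R only because silicon on O4 changes the CIP ranking; the geometry is that of the target throughout. Compounds 1, 3, 7, 13 and 26 are taken as purchasable.

Step 1
Reactants: 1 methyl (4S)-2,2-dimethyl-1,3-dioxolane-4-carboxylate
Product: 2 (4S)-N-methoxy-N,2,2-trimethyl-1,3-dioxolane-4-carboxamide
Conditions: MeNHOMe·HCl, iPrMgCl, THF, −20 to 0 °C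
Reagents that add atoms: N,O-dimethylhydroxylamine hydrochloride, CNOC.Cl
Why: Weinreb amide formation by aminolysis of the ester with the chloromagnesium amide, which is too hindered and used too cold to enolise the α-alkoxy stereocentre.

Step 2
Reactants: 3 1,2-bis(benzyloxy)-4-bromobenzene; 2 (4S)-N-methoxy-N,2,2-trimethyl-1,3-dioxolane-4-carboxamide
Product: 5 [3,4-bis(benzyloxy)phenyl][(4S)-2,2-dimethyl-1,3-dioxolan-4-yl]methanone, via aryl Grignard reagent 4 (not isolated)
Conditions: Mg, THF, 40 °C; then 2, THF, 0 °C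
Reagents that add atoms: none
Why: Grignard addition to a Weinreb amide stops at the ketone because the magnesium-chelated adduct collapses only on work-up, and C3 is not touched.

Step 3
Reactants: 5 [3,4-bis(benzyloxy)phenyl][(4S)-2,2-dimethyl-1,3-dioxolan-4-yl]methanone
Product: 6 (R)-[3,4-bis(benzyloxy)phenyl][(4S)-2,2-dimethyl-1,3-dioxolan-4-yl]methanol
Conditions: Zn(BH4)2, Et2O, −30 to 0 °C
Reagents that add atoms: none
Why: Cram-chelate reduction in which zinc ties the ketone oxygen to the dioxolane oxygen on C3 and hydride enters from the face of the small C3 hydrogen, which should set C2 as R with O1 anti to O3.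

Step 4
Reactants: 6 (R)-[3,4-bis(benzyloxy)phenyl][(4S)-2,2-dimethyl-1,3-dioxolan-4-yl]methanol; 7 trichloroethylene
Product: 9 (4S)-4-[(R)-[3,4-bis(benzyloxy)phenyl][(E)-1,2-dichloroethenyloxy]methyl]-2,2-dimethyl-1,3-dioxolane, via dichloroacetylene 8 (not isolated)
Conditions: KH, THF, 0 °C; then 7, −50 °C to rt
Reagents that add atoms: none
Why: Known route to 1,2-dichlorovinyl ethers in which the potassium alkoxide adds anti across dichloroacetylene released from trichloroethylene; the acetonide is inert to base and offers no group that could migrate to the alkoxide.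

Step 5
Reactants: 9 (4S)-4-[(R)-[3,4-bis(benzyloxy)phenyl][(E)-1,2-dichloroethenyloxy]methyl]-2,2-dimethyl-1,3-dioxolane
Product: 10 (2S,3R)-3-[3,4-bis(benzyloxy)phenyl]-3-[(E)-1,2-dichloroethenyloxy]propane-1,2-diol
Conditions: AcOH/THF/H2O (3:1:1), 40 °C
Reagents that add atoms: none
Why: Acid hydrolysis of a terminal acetonide, which the chlorinated enol ether should tolerate because its double bond is too electron-poor to be protonated by acetic acid.

Step 6
Reactants: 10 (2S,3R)-3-[3,4-bis(benzyloxy)phenyl]-3-[(E)-1,2-dichloroethenyloxy]propane-1,2-diol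
Product: 11 (2S,3R)-3-[3,4-bis(benzyloxy)phenyl]-3-[(E)-1,2-dichloroethenyloxy]-1,2-bis(triethylsilyloxy)propane
Conditions: TESCl, imidazole, DMF, 0 °C to rt
Reagents that add atoms: chlorotriethylsilane, CC[Si](Cl)(CC)CC
Why: Standard silylation of both hydroxyls; TES is chosen because its primary ether can be oxidised directly in the next step and its secondary ether can later be cleaved beside a TBS ether.

Step 7
Reactants: 11 (2S,3R)-3-[3,4-bis(benzyloxy)phenyl]-3-[(E)-1,2-dichloroethenyloxy]-1,2-bis(triethylsilyloxy)propane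
Product: 12 (2R,3R)-3-[3,4-bis(benzyloxy)phenyl]-3-[(E)-1,2-dichloroethenyloxy]-2-(triethylsilyloxy)propanal
Conditions: (COCl)2, DMSO, CH2Cl2, −78 to −40 °C; then Et3N, −78 to 0 °C
Reagents that add atoms: none
Why: Swern oxidation of a bis-TES ether is known to cleave and oxidise only the primary silyl ether, and should give the α-silyloxy aldehyde without epimerisation at low temperature.

Step 8
Reactants: 13 benzyl formate
Product: 14 benzyl 2,2-dichloroethenyl ether
Conditions: PPh3, CCl4, THF, 60 °C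
Reagents that add atoms: carbon tetrachloride, ClC(Cl)(Cl)Cl
Why: Wittig-type dichloromethylenation of a formate by the ylide Ph3P=CCl2 formed from PPh3 and CCl4, a known entry to 2,2-dichlorovinyl ethers; the formyl carbonyl is the only electrophile in 13.

Step 9
Reactants: 14 benzyl 2,2-dichloroethenyl ether
Product: 17 (benzyloxy)ethyne, via benzyl chloroethynyl ether 15 (not isolated), via lithium (benzyloxy)acetylide 16 (not isolated)
Conditions: nBuLi (2.2 equiv), THF, −78 to −40 °C; then MeOH, −78 °C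
Reagents that add atoms: none
Why: Dehydrochlorination to the chloroalkynyl ether followed by chlorine–lithium exchange is the standard conversion of dichlorovinyl ethers into lithium alkoxyacetylides, and cold protonation keeps the benzyl alkynyl ether below the temperature of its [3,3] rearrangement; 17 is kept cold in solution and used soon.

Step 10
Reactants: 17 (benzyloxy)ethyne; 12 (2R,3R)-3-[3,4-bis(benzyloxy)phenyl]-3-[(E)-1,2-dichloroethenyloxy]-2-(triethylsilyloxy)propanal
Product: 19 (1R,2S,3S)-1-[3,4-bis(benzyloxy)phenyl]-5-(benzyloxy)-1-[(E)-1,2-dichloroethenyloxy]-2-(triethylsilyloxy)pent-4-yn-3-ol, via alkynyl Grignard reagent 18 (not isolated)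
Conditions: EtMgBr, THF, 0 °C; then 12, −78 to −20 °C; aq NH4Cl
Reagents that add atoms: none
Why: Arens–van Dorp-type addition of an alkoxyethynyl Grignard reagent to an aldehyde under Felkin–Anh control: the silyl ether binds magnesium poorly, so the nucleophile should enter anti to the α-silyloxy group and set C4 as S with O4 anti to O3, and the weakly basic magnesium alkoxide should not trigger silyl migration; the minor epimer would be removed by chromatography.

Step 11
Reactants: 19 (1R,2S,3S)-1-[3,4-bis(benzyloxy)phenyl]-5-(benzyloxy)-1-[(E)-1,2-dichloroethenyloxy]-2-(triethylsilyloxy)pent-4-yn-3-ol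
Product: 20 (1R,2R,3S)-1-[3,4-bis(benzyloxy)phenyl]-5-(benzyloxy)-3-(tert-butyldimethylsilyloxy)-1-[(E)-1,2-dichloroethenyloxy]-2-(triethylsilyloxy)pent-4-yne
Conditions: TBSCl, imidazole, 4-(dimethylamino)pyridine, DMF, rt
Reagents that add atoms: tert-butyldimethylsilyl chloride, CC(C)(C)[Si](C)(C)Cl
Why: Silylation of the propargylic alcohol under basic conditions that spare the acid-sensitive alkynyl ether and block Meyer–Schuster rearrangement.

Step 12
Reactants: 20 (1R,2R,3S)-1-[3,4-bis(benzyloxy)phenyl]-5-(benzyloxy)-3-(tert-butyldimethylsilyloxy)-1-[(E)-1,2-dichloroethenyloxy]-2-(triethylsilyloxy)pent-4-yne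
Product: 23 (1R,2R,3S)-1-[3,4-bis(benzyloxy)phenyl]-5-(benzyloxy)-3-(tert-butyldimethylsilyloxy)-1-(ethynyloxy)-2-(triethylsilyloxy)pent-4-yne, via chloroethynyl ether 21 (not isolated), via lithium alkynyl ether 22 (not isolated)
Conditions: nBuLi (2.2 equiv), THF, −78 to −40 °C; then MeOH, −78 °C
Reagents that add atoms: none
Why: Completion of the trichloroethylene route on the C2 oxygen by dehydrochlorination, chlorine–lithium exchange and cold protonation; silyl ethers, benzyl ethers and the internal alkynyl ether should not react with nBuLi at this temperature.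

Step 13
Reactants: 23 (1R,2R,3S)-1-[3,4-bis(benzyloxy)phenyl]-5-(benzyloxy)-3-(tert-butyldimethylsilyloxy)-1-(ethynyloxy)-2-(triethylsilyloxy)pent-4-yne; 17 (benzyloxy)ethyne
Product: 24 (2R,3R,4S)-5,7-bis(benzyloxy)-2-[3,4-bis(benzyloxy)phenyl]-4-(tert-butyldimethylsilyloxy)-3-(triethylsilyloxy)chromane
Conditions: Cp*RuCl(cod) (10 mol %), ClCH2CH2Cl, 0 °C to rt, 23 added slowly to 17 (3 equiv)
Reagents that add atoms: none
Why: Proposed new method: the closest known reaction type is the Cp*RuCl(cod)-catalysed [2+2+2] cyclotrimerisation of 1,6- and 1,7-diynes that carry one substituted terminus with terminal alkynes, which delivers meta-substituted arenes, but a case with oxygen on all three alkynes is not known. Divalent ruthenium is expected to couple the two alkynes of 23 oxidatively to a bicyclic ruthenacyclopentatriene, an event that forms C4a–C8a and closes the six-membered ring C by annulation across the O1–C2–C3–C4 tether. Coordination and insertion of 17 followed by reductive elimination should then form C5–C6 and C7–C8 and close ring A in the formal [2+2+2] mode. No stereocentre is created, and C2, C3 and C4 are spectators that the neutral catalyst can neither epimerise nor ionise because C4 is still only a propargylic silyl ether, while a temperature at or below room temperature keeps the benzyl alkynyl ethers and the secondary ethynyl ether below the onset of their sigmatropic and retro-ene decay. The selectivity needed is the 5,7 (meta) placement of the third alkyne: the benzyloxy-bearing C5 end of the metallacycle is the hindered one, so the oxygen-bearing carbon of 17 should bond to the open C8 end, and the polarisation of the alkynyl ether points the same way. Cross-reaction rather than homotrimerisation of 17 or dimerisation of 23 is to be secured by slow addition of 23 to an excess of 17.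

Step 14
Reactants: 24 (2R,3R,4S)-5,7-bis(benzyloxy)-2-[3,4-bis(benzyloxy)phenyl]-4-(tert-butyldimethylsilyloxy)-3-(triethylsilyloxy)chromane
Product: 25 (2R,3R,4S)-5,7-bis(benzyloxy)-2-[3,4-bis(benzyloxy)phenyl]-4-(tert-butyldimethylsilyloxy)chroman-3-ol
Conditions: HF·pyridine, pyridine, THF, 0 °C
Reagents that add atoms: none
Why: Selective desilylation, since a secondary TES ether is cleaved much faster than the hindered benzylic TBS ether and the pyridine buffer keeps the medium too weakly acidic to ionise C4.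

Step 15
Reactants: 25 (2R,3R,4S)-5,7-bis(benzyloxy)-2-[3,4-bis(benzyloxy)phenyl]-4-(tert-butyldimethylsilyloxy)chroman-3-ol; 26 3,4,5-tris(benzyloxy)benzoic acid
Product: 27 (2R,3R,4S)-5,7-bis(benzyloxy)-2-[3,4-bis(benzyloxy)phenyl]-4-(tert-butyldimethylsilyloxy)chroman-3-yl 3,4,5-tris(benzyloxy)benzoate
Conditions: DCC, 4-(dimethylamino)pyridine, CH2Cl2, rt
Reagents that add atoms: none
Why: Steglich esterification, the standard way to put a tri-O-benzylgalloyl group on the 3-hydroxyl of protected flavan-3-ols.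

Step 16
Reactants: 27 (2R,3R,4S)-5,7-bis(benzyloxy)-2-[3,4-bis(benzyloxy)phenyl]-4-(tert-butyldimethylsilyloxy)chroman-3-yl 3,4,5-tris(benzyloxy)benzoate
Product: 28 (2R,3R,4S)-4-(tert-butyldimethylsilyloxy)-2-(3,4-dihydroxyphenyl)-5,7-dihydroxychroman-3-yl 3,4,5-trihydroxybenzoate
Conditions: H2 (1 atm), Pd(OH)2/C, EtOAc/THF, rt
Reagents that add atoms: none
Why: Hydrogenolysis of the seven aryl benzyl ethers in a neutral aprotic medium, in which the bulky silyl ether on C4 is expected to resist both ionisation and cleavage on palladium.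

Step 17
Reactants: 28 (2R,3R,4S)-4-(tert-butyldimethylsilyloxy)-2-(3,4-dihydroxyphenyl)-5,7-dihydroxychroman-3-yl 3,4,5-trihydroxybenzoate
Product: 29 (2R,3S,4S)-2-(3,4-dihydroxyphenyl)-4,5,7-trihydroxychroman-3-yl 3,4,5-trihydroxybenzoate
Conditions: Et3N·3HF, THF/MeCN, rt
Reagents that add atoms: none
Why: Fluoride cleavage of the last silyl ether with a slightly acidic reagent that forms no phenoxide, so that neither acyl migration from O3 to O4 nor loss of the C4 oxygen should be triggered.

**Compound list**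
1 | methyl (4S)-2,2-dimethyl-1,3-dioxolane-4-carboxylate | COC(=O)[C@@H]1COC(C)(C)O1 | starting material
2 | (4S)-N-methoxy-N,2,2-trimethyl-1,3-dioxolane-4-carboxamide | CON(C)C(=O)[C@@H]1COC(C)(C)O1 | intermediate
3 | 1,2-bis(benzyloxy)-4-bromobenzene | Brc1ccc(OCc2ccccc2)c(OCc2ccccc2)c1 | starting material
4 | [3,4-bis(benzyloxy)phenyl]magnesium bromide | Br[Mg]c1ccc(OCc2ccccc2)c(OCc2ccccc2)c1 | intermediate
5 | [3,4-bis(benzyloxy)phenyl][(4S)-2,2-dimethyl-1,3-dioxolan-4-yl]methanone | O=C(c1ccc(OCc2ccccc2)c(OCc2ccccc2)c1)[C@@H]1COC(C)(C)O1 | intermediate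
6 | (R)-[3,4-bis(benzyloxy)phenyl][(4S)-2,2-dimethyl-1,3-dioxolan-4-yl]methanol | CC1(C)O[C@@H](CO1)[C@@H](c1ccc(OCc2ccccc2)c(OCc2ccccc2)c1)O | intermediate
7 | trichloroethylene | ClC=C(Cl)Cl | starting material
8 | dichloroacetylene | ClC#CCl | intermediate
9 | (4S)-4-[(R)-[3,4-bis(benzyloxy)phenyl][(E)-1,2-dichloroethenyloxy]methyl]-2,2-dimethyl-1,3-dioxolane | CC1(C)O[C@@H](CO1)[C@@H](c1ccc(OCc2ccccc2)c(OCc2ccccc2)c1)O/C(Cl)=C\Cl | intermediate
10 | (2S,3R)-3-[3,4-bis(benzyloxy)phenyl]-3-[(E)-1,2-dichloroethenyloxy]propane-1,2-diol | O[C@@H](CO)[C@@H](c1ccc(OCc2ccccc2)c(OCc2ccccc2)c1)O/C(Cl)=C\Cl | intermediate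
11 | (2S,3R)-3-[3,4-bis(benzyloxy)phenyl]-3-[(E)-1,2-dichloroethenyloxy]-1,2-bis(triethylsilyloxy)propane | CC[Si](CC)(CC)O[C@@H](CO[Si](CC)(CC)CC)[C@@H](c1ccc(OCc2ccccc2)c(OCc2ccccc2)c1)O/C(Cl)=C\Cl | intermediate
12 | (2R,3R)-3-[3,4-bis(benzyloxy)phenyl]-3-[(E)-1,2-dichloroethenyloxy]-2-(triethylsilyloxy)propanal | CC[Si](CC)(CC)O[C@@H](C=O)[C@@H](c1ccc(OCc2ccccc2)c(OCc2ccccc2)c1)O/C(Cl)=C\Cl | intermediate
13 | benzyl formate | O=COCc1ccccc1 | starting material
14 | benzyl 2,2-dichloroethenyl ether | ClC(Cl)=COCc1ccccc1 | intermediate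
15 | benzyl chloroethynyl ether | ClC#COCc1ccccc1 | intermediate
16 | lithium (benzyloxy)acetylide | [Li]C#COCc1ccccc1 | intermediate
17 | (benzyloxy)ethyne (benzyl ethynyl ether) | C#COCc1ccccc1 | intermediate
18 | [(benzyloxy)ethynyl]magnesium bromide | Br[Mg]C#COCc1ccccc1 | intermediate
19 | (1R,2S,3S)-1-[3,4-bis(benzyloxy)phenyl]-5-(benzyloxy)-1-[(E)-1,2-dichloroethenyloxy]-2-(triethylsilyloxy)pent-4-yn-3-ol | CC[Si](CC)(CC)O[C@@H]([C@@H](O)C#COCc1ccccc1)[C@@H](c1ccc(OCc2ccccc2)c(OCc2ccccc2)c1)O/C(Cl)=C\Cl | intermediate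
20 | (1R,2R,3S)-1-[3,4-bis(benzyloxy)phenyl]-5-(benzyloxy)-3-(tert-butyldimethylsilyloxy)-1-[(E)-1,2-dichloroethenyloxy]-2-(triethylsilyloxy)pent-4-yne | CC[Si](CC)(CC)O[C@@H]([C@@H](O[Si](C)(C)C(C)(C)C)C#COCc1ccccc1)[C@@H](c1ccc(OCc2ccccc2)c(OCc2ccccc2)c1)O/C(Cl)=C\Cl | intermediate
21 | (1R,2R,3S)-1-[3,4-bis(benzyloxy)phenyl]-5-(benzyloxy)-3-(tert-butyldimethylsilyloxy)-1-[(chloroethynyl)oxy]-2-(triethylsilyloxy)pent-4-yne | CC[Si](CC)(CC)O[C@@H]([C@@H](O[Si](C)(C)C(C)(C)C)C#COCc1ccccc1)[C@@H](c1ccc(OCc2ccccc2)c(OCc2ccccc2)c1)OC#CCl | intermediate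
22 | lithium acetylide of 23 (lithium on the terminal carbon of the ethynyl ether) | CC[Si](CC)(CC)O[C@@H]([C@@H](O[Si](C)(C)C(C)(C)C)C#COCc1ccccc1)[C@@H](c1ccc(OCc2ccccc2)c(OCc2ccccc2)c1)OC#C[Li] | intermediate
23 | (1R,2R,3S)-1-[3,4-bis(benzyloxy)phenyl]-5-(benzyloxy)-3-(tert-butyldimethylsilyloxy)-1-(ethynyloxy)-2-(triethylsilyloxy)pent-4-yne | CC[Si](CC)(CC)O[C@@H]([C@@H](O[Si](C)(C)C(C)(C)C)C#COCc1ccccc1)[C@@H](c1ccc(OCc2ccccc2)c(OCc2ccccc2)c1)OC#C | intermediate
24 | (2R,3R,4S)-5,7-bis(benzyloxy)-2-[3,4-bis(benzyloxy)phenyl]-4-(tert-butyldimethylsilyloxy)-3-(triethylsilyloxy)chromane | CC[Si](CC)(CC)O[C@@H]1[C@@H](c2ccc(OCc3ccccc3)c(OCc3ccccc3)c2)Oc2cc(OCc3ccccc3)cc(OCc3ccccc3)c2[C@@H]1O[Si](C)(C)C(C)(C)C | intermediate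
25 | (2R,3R,4S)-5,7-bis(benzyloxy)-2-[3,4-bis(benzyloxy)phenyl]-4-(tert-butyldimethylsilyloxy)chroman-3-ol | O[C@@H]1[C@@H](c2ccc(OCc3ccccc3)c(OCc3ccccc3)c2)Oc2cc(OCc3ccccc3)cc(OCc3ccccc3)c2[C@@H]1O[Si](C)(C)C(C)(C)C | intermediate
26 | 3,4,5-tris(benzyloxy)benzoic acid | O=C(O)c1cc(OCc2ccccc2)c(OCc2ccccc2)c(OCc2ccccc2)c1 | starting material
27 | (2R,3R,4S)-5,7-bis(benzyloxy)-2-[3,4-bis(benzyloxy)phenyl]-4-(tert-butyldimethylsilyloxy)chroman-3-yl 3,4,5-tris(benzyloxy)benzoate | O=C(O[C@@H]1[C@@H](c2ccc(OCc3ccccc3)c(OCc3ccccc3)c2)Oc2cc(OCc3ccccc3)cc(OCc3ccccc3)c2[C@@H]1O[Si](C)(C)C(C)(C)C)c1cc(OCc2ccccc2)c(OCc2ccccc2)c(OCc2ccccc2)c1 | intermediate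
28 | (2R,3R,4S)-4-(tert-butyldimethylsilyloxy)-2-(3,4-dihydroxyphenyl)-5,7-dihydroxychroman-3-yl 3,4,5-trihydroxybenzoate | O=C(O[C@@H]1[C@@H](c2ccc(O)c(O)c2)Oc2cc(O)cc(O)c2[C@@H]1O[Si](C)(C)C(C)(C)C)c1cc(O)c(O)c(O)c1 | intermediate
29 | (2R,3S,4S)-2-(3,4-dihydroxyphenyl)-4,5,7-trihydroxychroman-3-yl 3,4,5-trihydroxybenzoate | O=C(O[C@@H]1[C@@H](c2ccc(O)c(O)c2)Oc2cc(O)cc(O)c2[C@@H]1O)c1cc(O)c(O)c(O)c1 | target

**Count**
Total: 17 steps. Longest linear sequence: 15 steps (steps 1–7 and 10–17, from 1 to 29); steps 8 and 9 form the side branch that supplies 17.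

**Steps most likely to fail**

1. Step 13. The ruthenacycle may not form from two electron-rich alkynyl ethers, because the terminal one can tautomerise on the metal to an alkoxyvinylidene and be lost. Homotrimerisation of 17 may also outrun the cross-reaction, or 17 may insert in the ortho sense.
Fallback by known chemistry, setting out from 3 and coming back at 24: the chroman is built by the chalcone route to dihydroflavonols. Bromine–lithium exchange on 3 (nBuLi, −78 °C) and formylation with DMF would give 3,4-bis(benzyloxy)benzaldehyde F1. Commercial 2'-hydroxy-4',6'-bis(benzyloxy)acetophenone would be protected with MOMCl and iPr2NEt as 1-[2,4-bis(benzyloxy)-6-(methoxymethoxy)phenyl]ethan-1-one F2. Claisen–Schmidt condensation of F1 and F2 (KOH, EtOH) would give the (E)-chalcone F3, and Juliá–Colonna epoxidation (poly-L-leucine, H2O2, base) the (2R,3S)-epoxy ketone F4. HCl in MeOH would remove the MOM group, and the freed phenol would open the epoxide at the benzylic carbon with inversion to give (2R,3R)-5,7,3',4'-tetra-O-benzyltaxifolin F5. TESCl and imidazole would give the 3-O-triethylsilyl ketone F6. LiBH(sBu)3 at −78 °C should attack the C4 ketone from the equatorial side and give the 3,4-cis alcohol F7, and TBSOTf with 2,6-lutidine would then give 24.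

2. Step 16. Reductive cleavage of the benzylic C4–O bond, or its solvolysis once the ring A phenols are free, would erase the C4 carbinol.

3. Step 10. Facial selectivity may be modest, since the α-silyloxy and β-alkoxy stereocentres of the aldehyde need not reinforce each other, and the silyl group may migrate in the alkoxide.
Fallback setting out from 19 (as the epimer mixture) and coming back at 19: C4 is set by reagent control. Dess–Martin periodinane with NaHCO3 would oxidise the mixture to the ynone F8. Corey–Bakshi–Shibata reduction with (R)-2-methyl-CBS-oxazaborolidine and catecholborane at −78 °C, in which the alkyne acts as the small group, should return 19 as the (3S) alcohol.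

**Further compounds**
F1 | step 13 | 3,4-bis(benzyloxy)benzaldehyde | O=Cc1ccc(OCc2ccccc2)c(OCc2ccccc2)c1
F2 | step 13 | 1-[2,4-bis(benzyloxy)-6-(methoxymethoxy)phenyl]ethan-1-one | CC(=O)c1c(OCOC)cc(OCc2ccccc2)cc1OCc1ccccc1
F3 | step 13 | (E)-1-[2,4-bis(benzyloxy)-6-(methoxymethoxy)phenyl]-3-[3,4-bis(benzyloxy)phenyl]prop-2-en-1-one | O=C(/C=C/c1ccc(OCc2ccccc2)c(OCc2ccccc2)c1)c1c(OCOC)cc(OCc2ccccc2)cc1OCc1ccccc1
F4 | step 13 | [(2R,3S)-3-[3,4-bis(benzyloxy)phenyl]oxiran-2-yl][2,4-bis(benzyloxy)-6-(methoxymethoxy)phenyl]methanone | O=C([C@@H]1O[C@H]1c1ccc(OCc2ccccc2)c(OCc2ccccc2)c1)c1c(OCOC)cc(OCc2ccccc2)cc1OCc1ccccc1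
F5 | step 13 | (2R,3R)-5,7-bis(benzyloxy)-2-[3,4-bis(benzyloxy)phenyl]-3-hydroxychroman-4-one | O[C@@H]1[C@@H](c2ccc(OCc3ccccc3)c(OCc3ccccc3)c2)Oc2cc(OCc3ccccc3)cc(OCc3ccccc3)c2C1=O
F6 | step 13 | (2R,3R)-5,7-bis(benzyloxy)-2-[3,4-bis(benzyloxy)phenyl]-3-(triethylsilyloxy)chroman-4-one | CC[Si](CC)(CC)O[C@@H]1[C@@H](c2ccc(OCc3ccccc3)c(OCc3ccccc3)c2)Oc2cc(OCc3ccccc3)cc(OCc3ccccc3)c2C1=O
F7 | step 13 | (2R,3S,4S)-5,7-bis(benzyloxy)-2-[3,4-bis(benzyloxy)phenyl]-3-(triethylsilyloxy)chroman-4-ol | CC[Si](CC)(CC)O[C@@H]1[C@@H](c2ccc(OCc3ccccc3)c(OCc3ccccc3)c2)Oc2cc(OCc3ccccc3)cc(OCc3ccccc3)c2[C@@H]1O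
F8 | step 10 | (1R,2R)-1-[3,4-bis(benzyloxy)phenyl]-5-(benzyloxy)-1-[(E)-1,2-dichloroethenyloxy]-2-(triethylsilyloxy)pent-4-yn-3-one | CC[Si](CC)(CC)O[C@@H](C(=O)C#COCc1ccccc1)[C@@H](c1ccc(OCc2ccccc2)c(OCc2ccccc2)c1)O/C(Cl)=C\Cl
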